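The rate constants were set for the occasion; the rest is arithmetic.

The constants below describe free enzyme turning substrate into target, an impurity that takes enzyme away, and a leak of target to its isomer.

all flasks: substrate 0.020 M; free enzyme 0.05 mol%; impurity 2.1 µM; time 15 h

| flask | temperature | remark |
|---|---|---|
| midnight | 37 °C |  |
| noon |  | at 37 °C until 8.0 h, from then on at 7 °C |
| winter | 7 °C |  |
| summer | 22 °C |  |

    target + free enzyme ⇌ isomer of the product + free enzyme, rate k1*[free enzyme]*[target] forward; the back reaction follows from the equilibrium constant (K1 = 23, k1 = 12000 M⁻¹ h⁻¹, Ea1 = 59.0 kJ mol⁻¹, ΔH1 = 0 kJ mol⁻¹)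
    free enzyme + impurity → spent catalyst (k2 = 1.6 × 10⁶ M⁻¹ h⁻¹, Ea2 = 50.0 kJ mol⁻¹)
    substrate + free enzyme ⇌ complex (K3 = 130 M⁻¹, k3 = 1.1 × 10⁵ M⁻¹ h⁻¹, Ea3 = 49.0 kJ mol⁻¹, ΔH3 = −52.0 kJ mol⁻¹)
    crystals ⇌ target, rate k4*(cs4 - [target]) while solid is left; crystals form when [target] > cs4 (cs4 = 15 mM, k4 = 1.4 h⁻¹)
    complex ⇌ free enzyme + target (K5 = 0.030 M, k5 = 61 h⁻¹, Ea5 = 91.0 kJ mol⁻¹, ΔH5 = −33.0 kJ mol⁻¹)
    free enzyme → unfolded enzyme (k6 = 5.3 × 10⁻⁴ h⁻¹, Ea6 = 200 kJ mol⁻¹)
    (constants at 37 °C)

- the flask with the highest amount of target, in percent of the substrate charged ("all alike" if they lie within 1.5 percentage points) (midnight / noon / winter / summer / all alike)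
- final target, as a percentage of the substrate charged, in midnight
- final target, as a percentage of the substrate charged, in noon
- final target, as a percentage of the substrate charged, in winter
- final target, as a percentage of the substrate charged, in summer

- amounts and yields of target count crystals too
- given per volume of solution although it is solid: crystals
- all constants are for 37 °C and move with temperature by the activation energies and enthalpies

How much enzyme is there to work with?

The charge is 10.0 µM of free enzyme. The impurity takes enzyme one to one and 2.1 µM of it is charged, so I freeze the working enzyme at 7.90 µM.

What does that enzyme do in midnight?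

It binds substrate to complex, and complex releases target. In midnight release, at 61 h⁻¹, is slower than binding, at 2200 h⁻¹, and slower than falling apart, at 846 h⁻¹, so I take it as the rate-limiting step. I also freeze [substrate] at its charge. Add the rate constant of falling apart to that of release and divide by the rate constant of binding. That gives 8.25 mM, the Michaelis constant, where half the working enzyme sits as complex. At 0.020 M the loaded share, complex over working enzyme, is 70.8%.

And the rule?

The turnover rate is release constant times loaded share times working enzyme. In midnight it is 341 µM h⁻¹. Held over 15 h, that rate gives 5.11 mM, or 25.6% of the charge. This stays below the solubility, so I expect no crystals in midnight.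

A quarter of the substrate goes. Doesn't your freeze break?

It bends. At that point the loaded share in midnight is 64.3%, so my figure lies on the high side.

Is all of that conversion target?

No. I reckon midnight's free enzyme at 2.31 µM, which drains target at 0.0277 h⁻¹. Target stands on average for half the time, so midnight's target comes to about 21.2%.

Is the working enzyme really frozen?

In midnight, yes. By my reckoning the impurity in midnight has a lifetime of 0.271 h, and unfolding takes hardly any of the enzyme.

Now winter.

In winter release is slower by a factor 44, at 1.39 h⁻¹. The same reckoning gives 0.985 mM, a loaded share of 95.3%, and a turnover rate of 10.5 µM h⁻¹. Held over 15 h, that is 0.787% of the charge.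

The weak spot?

I reckon winter's free enzyme at 0.371 µM, so the impurity has a lifetime of about 13.4 h, which is not short against 15 h. I therefore put winter's conversion between 0.787% and 0.997%. Leakage to isomer is smaller there.

Your pick?

Of the flasks I reckoned, midnight converts most. Summer's temperature lies between, and I give it no number.

The forecast names midnight, with 18.8% in midnight, 11.8% in noon, 0.9% in winter and 5.1% in summer, on the ground that “turnover through the complex sets the rate and falls steeply on cooling”.

The simulation gives midnight as highest, with 18.9% in midnight, 12.1% in noon, 0.899% in winter and 5.17% in summer. Midnight's conversion of substrate at the end is 23.8%, against the 25.6% from the turnover rate. For noon I reckon midnight's turnover rate of 341 µM h⁻¹ for 8.0 h, then winter's 10.5 µM h⁻¹ for 7.00 h, which comes to 14.0% of the charge. Noon's conversion of substrate at the end stands at 13.6%.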